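The oxane is cut at O1–C2. In the ring O1, C2–C6, C2 is an ether carbon that carries the first two carbons of the arylethyl chain, so C2 and these two carbons can be treated as an allyl unit. A zerovalent-palladium allylic etherification then lets the C6 hydroxyl close the ring at the internal allyl terminus, sets C2 cis to the C6 aryl group and leaves a vinyl group for the later sp3–sp2 coupling. The precursor is an open-chain (E)-allylic methyl carbonate with a free benzylic C6 hydroxyl and a syn C4 silyl ether; a labile triethylsilyl group on O6 keeps the two oxygens apart until then.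

Key step: step 10

Remarks
- Labels: the oxane is numbered O1, C2 (vinyl, later arylethyl), C4 (oxygenated), C6 (aryl), and open-chain intermediates keep these labels. Ar = 3,4-bis(benzyloxy)-5-methoxyphenyl, TES = triethylsilyl, TBS = tert-butyldimethylsilyl.
- Stereodescriptors: the target is (2S,4S,6S) with C2 and C6 substituents cis and the C4 oxygen trans to both (axial). In the vinyl oxane 16 the same C2 arrangement is named R because vinyl outranks C3.
- Assumption: (S)-TRIP [(S)-3,3′-bis(2,4,6-triisopropylphenyl)-1,1′-binaphthyl-2,2′-diyl hydrogen phosphate] is taken to deliver allyl to the Si face of the aldehydes, which gives S at C6 and S at C4.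
- Ligand: the enantiomer of the diamide bisphosphine in step 10 is chosen to be the matched one; the chair preference of the substrate points to the same 2,6-cis product, so the ligand should reinforce the selectivity.
- Design: O6 carries TES (removed before the key step) and O4 carries TBS (kept until after the coupling). The alkene is cleaved with OsO4/NaIO4 and not with ozone, because of the electron-rich arene and the benzyl ethers.

Step 1
Reactants: 1 3,4-dihydroxy-5-methoxybenzaldehyde
Product: 2 3,4-bis(benzyloxy)-5-methoxybenzaldehyde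
Conditions: BnBr (2.4 equiv), K2CO3, DMF, 60 °C
Reagents that add atoms: benzyl bromide, BrCc1ccccc1
Why: Williamson etherification: K2CO3 deprotonates both phenols and the phenoxides displace bromide from benzyl bromide, the aldehyde being inert under these conditions.

Step 2
Reactants: 2 3,4-bis(benzyloxy)-5-methoxybenzaldehyde; 3 allylboronic acid pinacol ester
Product: 5 (1S)-1-Ar-but-3-en-1-ol, via pinacol borate ester 4 (not isolated)
Conditions: (S)-TRIP (5 mol %), toluene, 4 Å MS, −30 °C; aq. NaHCO3 work-up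
Reagents that add atoms: none
Why: Chiral phosphoric acid-catalysed allylboration through a closed chair-like six-membered transition state in which the acid activates the boronate; the (S)-catalyst should direct attack on the Si face of the aldehyde and so set C6 as S, and the borate ester 4 is hydrolysed on work-up.

Step 3
Reactants: 5 (1S)-1-Ar-but-3-en-1-ol
Product: 6 triethyl{[(1S)-1-Ar-but-3-en-1-yl]oxy}silane
Conditions: TESCl, imidazole, CH2Cl2, 0 °C to rt
Reagents that add atoms: chlorotriethylsilane, CC[Si](Cl)(CC)CC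
Why: Silylation of the secondary benzylic alcohol with a chlorosilane and imidazole, the triethylsilyl group being chosen because it can later be removed selectively beside a tert-butyldimethylsilyl ether.

Step 4
Reactants: 6 triethyl{[(1S)-1-Ar-but-3-en-1-yl]oxy}silane
Product: 8 (3S)-3-Ar-3-(triethylsilyloxy)propanal, via vicinal diol 7 (not isolated)
Conditions: OsO4 (2 mol %), NaIO4 (4 equiv), 2,6-lutidine, 1,4-dioxane/H2O, rt
Reagents that add atoms: sodium periodate, [Na+].[O-]I(=O)(=O)=O (terminal oxidant; the carbonyl oxygen is passed on by osmium tetroxide, O=[Os](=O)(=O)=O)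
Why: Lemieux–Johnson oxidation (dihydroxylation followed by periodate cleavage in the same flask, buffered by 2,6-lutidine) shortens the alkene to the aldehyde and avoids exposing the electron-rich arene and the benzyl ethers to ozone, while C6 is not touched.

Step 5
Reactants: 8 (3S)-3-Ar-3-(triethylsilyloxy)propanal; 3 allylboronic acid pinacol ester
Product: 10 (1S,3S)-1-Ar-1-(triethylsilyloxy)hex-5-en-3-ol, via pinacol borate ester 9 (not isolated)
Conditions: (S)-TRIP (10 mol %), toluene, 4 Å MS, −30 °C; aq. NaHCO3 work-up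
Reagents that add atoms: none
Why: Second chiral phosphoric acid-catalysed allylboration, in which the same catalyst should again deliver allyl to the Si face and set C4 as S (syn to C6) under catalyst control, the remote silyloxy centre exerting only a weak bias.

Step 6
Reactants: 10 (1S,3S)-1-Ar-1-(triethylsilyloxy)hex-5-en-3-ol
Product: 11 (1S,3S)-1-Ar-3-(tert-butyldimethylsilyloxy)-1-(triethylsilyloxy)hex-5-ene
Conditions: TBSOTf, 2,6-lutidine, CH2Cl2, −78 °C
Reagents that add atoms: tert-butyldimethylsilyl trifluoromethanesulfonate, CC(C)(C)[Si](C)(C)OS(=O)(=O)C(F)(F)F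
Why: Silylation of the secondary alcohol with the silyl triflate and a hindered pyridine base at low temperature, conditions that leave the triethylsilyl ether and both stereocentres untouched.

Step 7
Reactants: 12 (Z)-but-2-ene-1,4-diol
Product: 13 (Z)-but-2-ene-1,4-diyl dimethyl dicarbonate
Conditions: ClCO2Me (2.5 equiv), pyridine, CH2Cl2, 0 °C
Reagents that add atoms: methyl chloroformate, COC(=O)Cl
Why: Acylation of the two primary allylic hydroxyls with a chloroformate and pyridine gives the bis(carbonate) with the Z alkene unchanged.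

Step 8
Reactants: 11 (1S,3S)-1-Ar-3-(tert-butyldimethylsilyloxy)-1-(triethylsilyloxy)hex-5-ene; 13 (Z)-but-2-ene-1,4-diyl dimethyl dicarbonate
Product: 14 (2E,5S,7S)-7-Ar-5-(tert-butyldimethylsilyloxy)-7-(triethylsilyloxy)hept-2-en-1-yl methyl carbonate
Conditions: 13 (3 equiv), second-generation Grubbs catalyst (5 mol %), CH2Cl2, 40 °C
Reagents that add atoms: none
Why: Olefin cross-metathesis of the terminal alkene with an excess of the symmetric allylic bis(carbonate) should give mainly the more stable E alkene, and the silyl ethers, benzyl ethers and carbonate are inert to the ruthenium carbene.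

Step 9
Reactants: 14 (2E,5S,7S)-7-Ar-5-(tert-butyldimethylsilyloxy)-7-(triethylsilyloxy)hept-2-en-1-yl methyl carbonate
Product: 15 (2E,5S,7S)-7-Ar-5-(tert-butyldimethylsilyloxy)-7-hydroxyhept-2-en-1-yl methyl carbonate
Conditions: HF·pyridine, pyridine, THF, 0 °C
Reagents that add atoms: none
Why: Chemoselective desilylation, since buffered HF·pyridine cleaves the triethylsilyl ether far faster than the bulkier tert-butyldimethylsilyl ether and does not attack the allylic carbonate or the electron-rich benzylic centre.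

Step 10
Reactants: 15 (2E,5S,7S)-7-Ar-5-(tert-butyldimethylsilyloxy)-7-hydroxyhept-2-en-1-yl methyl carbonate
Product: 16 (2R,4S,6S)-6-Ar-4-(tert-butyldimethylsilyloxy)-2-vinyloxane (2,6-cis; silyloxy group axial)
Conditions: Pd2(dba)3·CHCl3 (2.5 mol %), matched enantiomer of trans-N,N′-(cyclohexane-1,2-diyl)bis[2-(diphenylphosphino)benzamide] (7.5 mol %), degassed CH2Cl2, 0 °C to rt
Reagents that add atoms: none
Why: Zerovalent palladium ionises the allylic carbonate with inversion to a cationic π-allyl complex (divalent palladium), loss of CO2 leaves methoxide, which deprotonates the C6 hydroxyl, and the alkoxide attacks the internal allyl carbon C2 on the face opposite palladium and releases the catalyst. The closest known reaction type is the intramolecular Tsuji–Trost asymmetric allylic etherification that converts hydroxy allylic carbonates into 2-vinyl oxanes. The ring O1–C2–C3–C4–C5–C6 closes in the 6-exo mode at the substituted allyl terminus, whereas attack at the CH2 terminus would need an eight-membered ring and is not expected. The new stereocentre C2 is set under Curtin–Hammett control: the diastereomeric π-allyl complexes exchange the palladium-bound face by η3–η1–η3 slippage at the CH2 terminus, the chiral pocket of the ligand favours closure from one of them, and the chair-like transition state places the C6 aryl and the incipient vinyl group equatorial with the C4 silyloxy group axial, which gives the 2,6-cis (2R) product. The selectivity needed is C2 cis to C6, and the substrate secures it because the trans isomer would force the vinyl group axial and syn to the axial C4 silyloxy group; E purity of 15 matters, since an anti π-allyl from Z material could close before it equilibrates. Benzyl ethers, the silyl ether and the aryl methyl ether are inert to the catalyst.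

Step 11
Reactants: 17 4-bromo-2-methoxyphenol
Product: 18 1-(benzyloxy)-4-bromo-2-methoxybenzene
Conditions: BnBr, K2CO3, DMF, rt
Reagents that add atoms: benzyl bromide, BrCc1ccccc1
Why: Williamson etherification of the phenol, which masks it for the coupling and lets all three phenols be released together at the end.

Step 12
Reactants: 16 (2R,4S,6S)-6-Ar-4-(tert-butyldimethylsilyloxy)-2-vinyloxane; 18 1-(benzyloxy)-4-bromo-2-methoxybenzene
Product: 20 (2S,4S,6S)-6-Ar-2-[2-(4-benzyloxy-3-methoxyphenyl)ethyl]-4-(tert-butyldimethylsilyloxy)oxane, via B-alkyl-9-BBN adduct 19 (not isolated)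
Conditions: 9-BBN, THF, 0 °C to rt; then 18, Pd(dppf)Cl2·CH2Cl2 (5 mol %), aq. K3PO4, DMF, 50 °C
Reagents that add atoms: none
Why: Anti-Markovnikov hydroboration of the vinyl group with 9-BBN followed by B-alkyl Suzuki–Miyaura coupling, in which the base-activated primary alkyl group is transferred to the arylpalladium bromide; no stereocentre takes part.

Step 13
Reactants: 20 (2S,4S,6S)-6-Ar-2-[2-(4-benzyloxy-3-methoxyphenyl)ethyl]-4-(tert-butyldimethylsilyloxy)oxane
Product: 21 (2S,4S,6S)-6-Ar-2-[2-(4-benzyloxy-3-methoxyphenyl)ethyl]oxan-4-ol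
Conditions: TBAF, THF, rt to 40 °C
Reagents that add atoms: none
Why: Fluoride-induced cleavage of the silyl ether, driven by the strength of the Si–F bond, which leaves the benzyl ethers, the ring and all three stereocentres untouched.

Step 14
Reactants: 21 (2S,4S,6S)-6-Ar-2-[2-(4-benzyloxy-3-methoxyphenyl)ethyl]oxan-4-ol
Product: 22 (2S,4S,6S)-6-Ar-2-[2-(4-benzyloxy-3-methoxyphenyl)ethyl]oxan-4-yl acetate
Conditions: Ac2O, pyridine, DMAP (cat.), CH2Cl2, rt
Reagents that add atoms: acetic anhydride, CC(=O)OC(C)=O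
Why: DMAP-catalysed acylation of the only free hydroxyl group, which proceeds with retention at C4 because the C–O bond is not broken.

Step 15
Reactants: 22 (2S,4S,6S)-6-Ar-2-[2-(4-benzyloxy-3-methoxyphenyl)ethyl]oxan-4-yl acetate
Product: 23 (2S,4S,6S)-2-(3,4-dihydroxy-5-methoxyphenyl)-6-[2-(4-hydroxy-3-methoxyphenyl)ethyl]oxan-4-yl acetate (CNP0143286.2)
Conditions: H2 (1 atm), Pd/C (10 wt %), EtOAc, rt
Reagents that add atoms: none
Why: Catalytic hydrogenolysis of the three aryl benzyl ethers, which cleave much faster than the cyclic benzylic C6–O1 ether in a neutral ester solvent at one atmosphere, so that the reaction can be stopped once debenzylation is complete; the acetate and the methyl ethers are inert.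

Compound list
1 | 3,4-dihydroxy-5-methoxybenzaldehyde | COc1cc(C=O)cc(O)c1O | starting material
2 | 3,4-bis(benzyloxy)-5-methoxybenzaldehyde | COc1cc(C=O)cc(OCc2ccccc2)c1OCc1ccccc1 | intermediate
3 | allylboronic acid pinacol ester | C=CCB1OC(C)(C)C(C)(C)O1 | starting material
4 | pinacol borate ester of 5 (Bpin on O6) | C=CC[C@@H](c1cc(OCc2ccccc2)c(OCc2ccccc2)c(OC)c1)OB1OC(C)(C)C(C)(C)O1 | intermediate
5 | (1S)-1-[3,4-bis(benzyloxy)-5-methoxyphenyl]but-3-en-1-ol | C=CC[C@@H](c1cc(OCc2ccccc2)c(OCc2ccccc2)c(OC)c1)O | intermediate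
6 | triethyl{[(1S)-1-Ar-but-3-en-1-yl]oxy}silane | C=CC[C@@H](c1cc(OCc2ccccc2)c(OCc2ccccc2)c(OC)c1)O[Si](CC)(CC)CC | intermediate
7 | (4S)-4-Ar-4-(triethylsilyloxy)butane-1,2-diol, both C2 epimers | OCC(O)C[C@@H](c1cc(OCc2ccccc2)c(OCc2ccccc2)c(OC)c1)O[Si](CC)(CC)CC | intermediate
8 | (3S)-3-Ar-3-(triethylsilyloxy)propanal | O=CC[C@@H](c1cc(OCc2ccccc2)c(OCc2ccccc2)c(OC)c1)O[Si](CC)(CC)CC | intermediate
9 | pinacol borate ester of 10 (Bpin on O4) | C=CC[C@H](OB1OC(C)(C)C(C)(C)O1)C[C@@H](c1cc(OCc2ccccc2)c(OCc2ccccc2)c(OC)c1)O[Si](CC)(CC)CC | intermediate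
10 | (1S,3S)-1-Ar-1-(triethylsilyloxy)hex-5-en-3-ol | C=CC[C@H](O)C[C@@H](c1cc(OCc2ccccc2)c(OCc2ccccc2)c(OC)c1)O[Si](CC)(CC)CC | intermediate
11 | (1S,3S)-1-Ar-3-(tert-butyldimethylsilyloxy)-1-(triethylsilyloxy)hex-5-ene | C=CC[C@H](O[Si](C)(C)C(C)(C)C)C[C@@H](c1cc(OCc2ccccc2)c(OCc2ccccc2)c(OC)c1)O[Si](CC)(CC)CC | intermediate
12 | (Z)-but-2-ene-1,4-diol | OC/C=C\CO | starting material
13 | (Z)-but-2-ene-1,4-diyl dimethyl dicarbonate | COC(=O)OC/C=C\COC(=O)OC | intermediate
14 | (2E,5S,7S)-7-Ar-5-(tert-butyldimethylsilyloxy)-7-(triethylsilyloxy)hept-2-en-1-yl methyl carbonate | COC(=O)OC/C=C/C[C@H](O[Si](C)(C)C(C)(C)C)C[C@@H](c1cc(OCc2ccccc2)c(OCc2ccccc2)c(OC)c1)O[Si](CC)(CC)CC | intermediate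
15 | (2E,5S,7S)-7-Ar-5-(tert-butyldimethylsilyloxy)-7-hydroxyhept-2-en-1-yl methyl carbonate | COC(=O)OC/C=C/C[C@H](O[Si](C)(C)C(C)(C)C)C[C@@H](c1cc(OCc2ccccc2)c(OCc2ccccc2)c(OC)c1)O | intermediate
16 | (2R,4S,6S)-6-Ar-4-(tert-butyldimethylsilyloxy)-2-vinyloxane | C=C[C@H]1C[C@H](O[Si](C)(C)C(C)(C)C)C[C@@H](c2cc(OCc3ccccc3)c(OCc3ccccc3)c(OC)c2)O1 | intermediate
17 | 4-bromo-2-methoxyphenol | COc1cc(Br)ccc1O | starting material
18 | 1-(benzyloxy)-4-bromo-2-methoxybenzene | COc1cc(Br)ccc1OCc1ccccc1 | intermediate
19 | 9-{2-[(2S,4S,6S)-6-Ar-4-(tert-butyldimethylsilyloxy)oxan-2-yl]ethyl}-9-borabicyclo[3.3.1]nonane | B1(CC[C@H]2C[C@H](O[Si](C)(C)C(C)(C)C)C[C@@H](c3cc(OCc4ccccc4)c(OCc4ccccc4)c(OC)c3)O2)C2CCCC1CCC2 | intermediate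
20 | (2S,4S,6S)-6-Ar-2-[2-(4-benzyloxy-3-methoxyphenyl)ethyl]-4-(tert-butyldimethylsilyloxy)oxane | COc1cc(CC[C@H]2C[C@H](O[Si](C)(C)C(C)(C)C)C[C@@H](c3cc(OCc4ccccc4)c(OCc4ccccc4)c(OC)c3)O2)ccc1OCc1ccccc1 | intermediate
21 | (2S,4S,6S)-6-Ar-2-[2-(4-benzyloxy-3-methoxyphenyl)ethyl]oxan-4-ol | COc1cc(CC[C@H]2C[C@H](O)C[C@@H](c3cc(OCc4ccccc4)c(OCc4ccccc4)c(OC)c3)O2)ccc1OCc1ccccc1 | intermediate
22 | (2S,4S,6S)-6-Ar-2-[2-(4-benzyloxy-3-methoxyphenyl)ethyl]oxan-4-yl acetate | COc1cc(CC[C@H]2C[C@H](OC(C)=O)C[C@@H](c3cc(OCc4ccccc4)c(OCc4ccccc4)c(OC)c3)O2)ccc1OCc1ccccc1 | intermediate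
23 | (2S,4S,6S)-2-(3,4-dihydroxy-5-methoxyphenyl)-6-[2-(4-hydroxy-3-methoxyphenyl)ethyl]oxan-4-yl acetate | COc1cc(CC[C@H]2C[C@H](OC(C)=O)C[C@@H](c3cc(O)c(O)c(OC)c3)O2)ccc1O | target

Total step count: 15. Longest linear sequence: 13 steps (steps 1–6, 8–10 and 12–15); steps 7 and 11 prepare the two coupling partners.

Steps most likely to fail

Step 10. The closure may suffer from poor facial discrimination at C2 if ligand and chair preferences prove too weak, or from slow ring closure that lets β-hydride elimination to a diene or capture of the allyl cation by methoxide compete. The fallback leaves the π-allyl manifold. It sets out from 15: methanolysis of the methyl carbonate (K2CO3, MeOH, 0 °C) should give (2E,5S,7S)-7-Ar-5-(tert-butyldimethylsilyloxy)hept-2-ene-1,7-diol F1. A cationic monovalent gold catalyst (Ph3PAuCl/AgOTf, 4 Å MS, CH2Cl2, rt) then activates the alkene for anti addition of the C6 hydroxyl at C2 followed by anti loss of water. This dehydrative SN2′ cyclisation of a monoallylic diol is governed only by the chair preference of the substrate, and it comes back to the route at 16.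

Step 5. Catalyst control over the aliphatic β-silyloxy aldehyde may be insufficient, so that the syn and anti alcohols form together, and the aldehyde may lose silanol by β-elimination. The fallback sets C4 by kinetic resolution of an epoxide instead of by carbonyl allylation. It sets out from 6: epoxidation (mCPBA, NaHCO3, CH2Cl2, 0 °C) should give 2-[(2S)-2-Ar-2-(triethylsilyloxy)ethyl]oxirane as a mixture of epimers F2. Hydrolytic kinetic resolution with the antipode of the chiral (salen)Co(OAc) complex that consumes the unwanted epimer should leave (2R)-2-[(2S)-2-Ar-2-(triethylsilyloxy)ethyl]oxirane F3 and convert the other epimer into (2S,4S)-4-Ar-4-(triethylsilyloxy)butane-1,2-diol F4, which is separated. Opening of the epoxide at its terminal carbon with vinylMgBr and catalytic CuI (THF, −30 °C) comes back to the route at 10 and bypasses steps 4 and 5.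

Step 8. The metathesis may give incomplete E selectivity or self-metathesis of the terminal alkene; Z material would ionise to an anti π-allyl complex and erode the selectivity of step 10. The fallback builds the E alkene by olefination. It sets out from 11: Lemieux–Johnson cleavage (OsO4, NaIO4, 2,6-lutidine) should give, by way of the (4S,6S)-6-Ar-4-(tert-butyldimethylsilyloxy)-6-(triethylsilyloxy)hexane-1,2-diol F5, the aldehyde (3R,5S)-5-Ar-3-(tert-butyldimethylsilyloxy)-5-(triethylsilyloxy)pentanal F6. A Horner–Wadsworth–Emmons reaction with triethyl phosphonoacetate (LiCl, DBU, MeCN) should give ethyl (2E,5S,7S)-7-Ar-5-(tert-butyldimethylsilyloxy)-7-(triethylsilyloxy)hept-2-enoate F7. Reduction with i-Bu2AlH (CH2Cl2, −78 °C) should give (2E,5S,7S)-7-Ar-5-(tert-butyldimethylsilyloxy)-7-(triethylsilyloxy)hept-2-en-1-ol F8. Acylation with ClCO2Me and pyridine comes back to the route at 14.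

Further compounds
F1 | step 10 | (2E,5S,7S)-7-Ar-5-(tert-butyldimethylsilyloxy)hept-2-ene-1,7-diol | OC/C=C/C[C@H](O[Si](C)(C)C(C)(C)C)C[C@@H](c1cc(OCc2ccccc2)c(OCc2ccccc2)c(OC)c1)O
F2 | step 5 | 2-[(2S)-2-Ar-2-(triethylsilyloxy)ethyl]oxirane, mixture of epimers at the oxirane carbon | C1OC1C[C@@H](c1cc(OCc2ccccc2)c(OCc2ccccc2)c(OC)c1)O[Si](CC)(CC)CC
F3 | step 5 | (2R)-2-[(2S)-2-Ar-2-(triethylsilyloxy)ethyl]oxirane | C1O[C@@H]1C[C@@H](c1cc(OCc2ccccc2)c(OCc2ccccc2)c(OC)c1)O[Si](CC)(CC)CC
F4 | step 5 | (2S,4S)-4-Ar-4-(triethylsilyloxy)butane-1,2-diol | OC[C@@H](O)C[C@@H](c1cc(OCc2ccccc2)c(OCc2ccccc2)c(OC)c1)O[Si](CC)(CC)CC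
F5 | step 8 | (4S,6S)-6-Ar-4-(tert-butyldimethylsilyloxy)-6-(triethylsilyloxy)hexane-1,2-diol, both C2 epimers | OCC(O)C[C@H](O[Si](C)(C)C(C)(C)C)C[C@@H](c1cc(OCc2ccccc2)c(OCc2ccccc2)c(OC)c1)O[Si](CC)(CC)CC
F6 | step 8 | (3R,5S)-5-Ar-3-(tert-butyldimethylsilyloxy)-5-(triethylsilyloxy)pentanal | O=CC[C@H](O[Si](C)(C)C(C)(C)C)C[C@@H](c1cc(OCc2ccccc2)c(OCc2ccccc2)c(OC)c1)O[Si](CC)(CC)CC
F7 | step 8 | ethyl (2E,5S,7S)-7-Ar-5-(tert-butyldimethylsilyloxy)-7-(triethylsilyloxy)hept-2-enoate | CCOC(=O)/C=C/C[C@H](O[Si](C)(C)C(C)(C)C)C[C@@H](c1cc(OCc2ccccc2)c(OCc2ccccc2)c(OC)c1)O[Si](CC)(CC)CC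
F8 | step 8 | (2E,5S,7S)-7-Ar-5-(tert-butyldimethylsilyloxy)-7-(triethylsilyloxy)hept-2-en-1-ol | OC/C=C/C[C@H](O[Si](C)(C)C(C)(C)C)C[C@@H](c1cc(OCc2ccccc2)c(OCc2ccccc2)c(OC)c1)O[Si](CC)(CC)CC
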